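**Retrosynthetic overview**

1. Feature: C1 is a fully substituted ring carbon carrying the oxirane oxygen O1 and the C7–O7 arm, the retron of a 1,2-diol made from an exocyclic C1=C7 methylene. Without C7, the carbocycle (oxygens on C3, C2, C1, C6; alkene C4=C5) is a twofold-symmetric conduritol E tetrol.
2. Oxirane C1–O1–C6 (formed last): Mitsunobu cyclodehydration of the trans C1/C6 diol, after benzoylation of O7 and O2 and desilylation.
3. C1–O1 and C7–O7: OsO4–TMEDA dihydroxylation of the C1=C7 methylene, directed by the free C2 hydroxyl of a 3,6-bis-silylated methylene cyclohexenol.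
4. C1=C7: mono-oxidation of the homotopic C1/C2 diol of 3,6-di-O-TBS-conduritol E, then Takai–Lombardo methylenation.
5. Cyclohexene ring (formed first): ring-closing metathesis of a D-manno octa-1,7-diene made from 3,4-O-isopropylidene-D-mannitol through its bis-epoxide and a sulfonium ylide homologation.

Key step: step 9

Remark on locants: C1 = quaternary ring carbon, C2 = CH–OBz, C3 = CH–OH, C4=C5, C6 = oxirane CH, C7 = exocyclic CH2. These locants are kept for every carbocyclic intermediate. In the target O1, O2 and O3 lie on one ring face and C7 on the other.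

Assumption: 3,4-O-isopropylidene-D-mannitol is taken as a purchasable compound (otherwise two steps from D-mannitol via the triacetonide).

Remark on the chiral pool: the D-manno chain is erythro–threo–erythro with a central diol of D-threo configuration. It maps directly onto C3–C2–C1–C6 of the required enantiomer, so no carbinol centre has to be set by a diastereoselective carbonyl addition.

**Route**

Step 1
Reactants: 1 3,4-O-isopropylidene-D-mannitol
Product: 2 3,4-O-isopropylidene-1,6-di-O-(p-tolylsulfonyl)-D-mannitol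
Conditions: TsCl (2.1 equiv), pyridine, CH2Cl2, −20 → 0 °C
Reagents that add atoms: p-toluenesulfonyl chloride Cc1ccc(cc1)S(=O)(=O)Cl
Why: Selective sulfonylation, in which the two primary hydroxyls should react well ahead of the hindered secondary ones at low temperature and no stereocentre is touched.

Step 2
Reactants: 2 3,4-O-isopropylidene-1,6-di-O-(p-tolylsulfonyl)-D-mannitol
Product: 3 1,2:5,6-dianhydro-3,4-O-isopropylidene-D-mannitol
Conditions: K2CO3, MeOH, 0 °C → rt
Reagents that add atoms: none
Why: Intramolecular Williamson etherification (3-exo-tet) in which each secondary alkoxide displaces the neighbouring primary tosylate, so the C–O stereocentres are retained, while the trans-dioxolane disfavours anhydro-ring closure across the chain.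

Step 3
Reactants: 3 1,2:5,6-dianhydro-3,4-O-isopropylidene-D-mannitol
Product: 4 1,2,7,8-tetradeoxy-4,5-O-isopropylidene-D-manno-octa-1,7-dienitol
Conditions: Me3S+ I− (6 equiv), n-BuLi (6 equiv), THF, −10 °C → rt
Reagents that add atoms: trimethylsulfonium iodide C[S+](C)C.[I-]
Why: Epoxide-to-allylic-alcohol one-carbon homologation with the Corey–Chaykovsky sulfonium ylide, in which the ylide opens each terminal oxirane at CH2 and the β-alkoxy sulfonium salt is deprotonated by further ylide and loses dimethyl sulfide, leaving all four stereocentres untouched.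

Step 4
Reactants: 4 1,2,7,8-tetradeoxy-4,5-O-isopropylidene-D-manno-octa-1,7-dienitol
Product: 5 3,6-bis-O-(tert-butyldimethylsilyl) ether of 4
Conditions: TBSCl, imidazole, DMF, rt
Reagents that add atoms: tert-butyldimethylsilyl chloride CC(C)(C)[Si](C)(C)Cl
Why: Standard imidazole-mediated silylation of the two homotopic secondary allylic hydroxyls, with no change at any stereocentre.

Step 5
Reactants: 5 3,6-bis-O-(tert-butyldimethylsilyl) ether of 4
Product: 6 (3aS,4R,7R,7aS)-4,7-bis(tert-butyldimethylsilyloxy)-2,2-dimethyl-3a,4,7,7a-tetrahydro-1,3-benzodioxole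
Conditions: second-generation Grubbs catalyst (H2IMes)(PCy3)Cl2Ru=CHPh (cat.), CH2Cl2, 40 °C
Reagents that add atoms: none
Why: Ring-closing metathesis of the 1,7-diene to the cyclohexene, driven by loss of ethylene, for which dienes bridged by a trans-dioxolane are established substrates and in which no stereocentre changes.

Step 6
Reactants: 6 (3aS,4R,7R,7aS)-4,7-bis(tert-butyldimethylsilyloxy)-2,2-dimethyl-3a,4,7,7a-tetrahydro-1,3-benzodioxole
Product: 7 (1S,2S,3R,6R)-3,6-bis(tert-butyldimethylsilyloxy)cyclohex-4-ene-1,2-diol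
Conditions: PPTS (cat.), MeOH, rt → 40 °C
Reagents that add atoms: none
Why: Acid-catalysed transacetalisation, in which the strained trans-fused dioxolane should be far more labile than the secondary TBS ethers and so should be the only group released.

Step 7
Reactants: 7 (1S,2S,3R,6R)-3,6-bis(tert-butyldimethylsilyloxy)cyclohex-4-ene-1,2-diol
Product: 9 (2R,3R,6R)-2-hydroxy-3,6-bis(tert-butyldimethylsilyloxy)cyclohex-4-en-1-one, via dibutylstannylene acetal 8 (not isolated)
Conditions: Bu2SnO, toluene, reflux (−H2O); then NBS, 4 Å MS, CHCl3, rt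
Reagents that add atoms: none
Why: Stannylene-mediated mono-oxidation of a 1,2-diol (brominolysis of one Sn–O–CH unit), which stops at the α-hydroxy ketone, gives a single ketol because the twofold axis makes the two hydroxyls equivalent, and runs in a neutral medium that should not enolise C2 or C6.

Step 8
Reactants: 9 (2R,3R,6R)-2-hydroxy-3,6-bis(tert-butyldimethylsilyloxy)cyclohex-4-en-1-one
Product: 10 (2S,3R,6R)-3,6-bis(tert-butyldimethylsilyloxy)-1-methylidenecyclohex-4-en-2-ol
Conditions: Zn, CH2Br2, TiCl4, THF, −40 → 5 °C (reagent aged); then 9, CH2Cl2, 0 °C → rt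
Reagents that add atoms: dibromomethane BrCBr
Why: Takai–Lombardo methylenation, whose non-basic zinc–titanium methylene reagent converts enolisable ketones with β-leaving groups into methylenes without epimerisation or elimination and tolerates a free hydroxyl when used in excess.

Step 9
Reactants: 10 (2S,3R,6R)-3,6-bis(tert-butyldimethylsilyloxy)-1-methylidenecyclohex-4-en-2-ol
Product: 12 (1R,2R,3R,6R)-3,6-bis(tert-butyldimethylsilyloxy)-1-(hydroxymethyl)cyclohex-4-ene-1,2-diol, via osmate ester 11 (not isolated)
Conditions: OsO4 (1.05 equiv), TMEDA (1.1 equiv), CH2Cl2, −78 °C; then ethylenediamine, rt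
Reagents that add atoms: osmium tetroxide O=[Os](=O)(=O)=O
Why: TMEDA chelates OsO4 and makes its oxo ligands strong hydrogen-bond acceptors, so the reagent docks on the free C2 hydroxyl of 10 and adds by [3+2] cycloaddition across the neighbouring exocyclic C1=C7 bond, forming C1–O1 and C7–O7 suprafacially to give the hexavalent osmium glycolate 11, which ethylenediamine then releases. The closest known reaction type is the stoichiometric OsO4–TMEDA hydrogen-bond-directed syn-dihydroxylation of cyclic allylic alcohols. No ring of the target closes here; the only ring formed is the transient five-membered osmate chelate. The one new stereocentre, quaternary C1, is set by delivery from the face of the C2 hydroxyl, so O1 ends cis to O2 and C7 on the opposite face, and the C6 silyl ether on that opposite face reinforces the same outcome sterically. The step needs site selectivity for C1=C7 over C4=C5 and face selectivity for the O2 face: the ring alkene has no free allylic hydroxyl, is flanked by two bulky silyloxy carbons and is electron-poorer, so one equivalent of oxidant at −78 °C should leave it untouched.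

Step 10
Reactants: 12 (1R,2R,3R,6R)-3,6-bis(tert-butyldimethylsilyloxy)-1-(hydroxymethyl)cyclohex-4-ene-1,2-diol
Product: 13 [(1R,2R,3R,6R)-2-benzoyloxy-3,6-bis(tert-butyldimethylsilyloxy)-1-hydroxycyclohex-4-en-1-yl]methyl benzoate
Conditions: BzCl (2.5 equiv), pyridine, DMAP (cat.), CH2Cl2, 0 °C → rt
Reagents that add atoms: benzoyl chloride O=C(Cl)c1ccccc1
Why: DMAP-catalysed acylation, which should take the primary O7 and the secondary O2 hydroxyls while the tertiary C1 hydroxyl stays free, so the triol differentiates itself.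

Step 11
Reactants: 13 [(1R,2R,3R,6R)-2-benzoyloxy-3,6-bis(tert-butyldimethylsilyloxy)-1-hydroxycyclohex-4-en-1-yl]methyl benzoate
Product: 14 [(1S,2R,3R,6R)-2-benzoyloxy-1,3,6-trihydroxycyclohex-4-en-1-yl]methyl benzoate
Conditions: HF·pyridine, pyridine, THF, 0 °C → rt
Reagents that add atoms: none
Why: Fluoride-mediated Si–O cleavage under weakly acidic conditions, which should remove both TBS ethers without the base-induced benzoyl shifts (O2 to O3, O7 to O1) that a basic fluoride source could trigger.

Step 12
Reactants: 14 [(1S,2R,3R,6R)-2-benzoyloxy-1,3,6-trihydroxycyclohex-4-en-1-yl]methyl benzoate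
Product: 15 [(1S,2R,3R,6S)-2-benzoyloxy-3-hydroxy-7-oxabicyclo[4.1.0]hept-4-en-1-yl]methyl benzoate
Conditions: PPh3, DIAD, THF, 0 °C → rt
Reagents that add atoms: none
Why: Mitsunobu cyclodehydration, in which phosphorus activates the secondary O6 of the trans C1/C6 diol and the tertiary O1 displaces it with inversion at C6 (3-exo-tet, trans-diaxial) to give the cis-fused oxirane on the face of O2 and O3, while the C3 hydroxyl has no internal nucleophile placed for backside attack and should return unchanged on work-up.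

**Compound list**

1 | 3,4-O-isopropylidene-D-mannitol (2R,3R,4R,5R) | OC[C@@H](O)[C@H]1OC(C)(C)O[C@@H]1[C@H](O)CO | starting material
2 | 3,4-O-isopropylidene-1,6-di-O-(p-tolylsulfonyl)-D-mannitol | Cc1ccc(cc1)S(=O)(=O)OC[C@@H](O)[C@H]1OC(C)(C)O[C@@H]1[C@H](O)COS(=O)(=O)c1ccc(C)cc1 | intermediate
3 | 1,2:5,6-dianhydro-3,4-O-isopropylidene-D-mannitol; (4R,5R)-2,2-dimethyl-4,5-bis[(2R)-oxiran-2-yl]-1,3-dioxolane | C1O[C@H]1[C@H]2OC(C)(C)O[C@@H]2[C@H]3CO3 | intermediate
4 | 1,2,7,8-tetradeoxy-4,5-O-isopropylidene-D-manno-octa-1,7-dienitol; (3R,4R,5R,6R)-4,5-O-isopropylideneocta-1,7-diene-3,4,5,6-tetrol | C=C[C@@H](O)[C@H]1OC(C)(C)O[C@@H]1[C@H](O)C=C | intermediate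
5 | 3,6-bis-O-TBS ether of 4; (4S,5S)-4,5-bis[(1R)-1-(tert-butyldimethylsilyloxy)prop-2-en-1-yl]-2,2-dimethyl-1,3-dioxolane | C=C[C@@H](O[Si](C)(C)C(C)(C)C)[C@H]1OC(C)(C)O[C@@H]1[C@H](O[Si](C)(C)C(C)(C)C)C=C | intermediate
6 | (3aS,4R,7R,7aS)-4,7-bis(tert-butyldimethylsilyloxy)-2,2-dimethyl-3a,4,7,7a-tetrahydro-1,3-benzodioxole (trans ring fusion; each silyloxy group cis to its neighbouring ring oxygen) | CC(C)(C)[Si](C)(C)O[C@@H]1C=C[C@@H](O[Si](C)(C)C(C)(C)C)[C@H]2OC(C)(C)O[C@H]12 | intermediate
7 | (1S,2S,3R,6R)-3,6-bis(tert-butyldimethylsilyloxy)cyclohex-4-ene-1,2-diol (3,6-di-O-TBS-conduritol E; O1/O2 trans, O2/O3 cis, O1/O6 cis) | CC(C)(C)[Si](C)(C)O[C@@H]1C=C[C@@H](O[Si](C)(C)C(C)(C)C)[C@@H](O)[C@@H]1O | intermediate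
8 | dibutylstannylene acetal of 7 (2,2-dibutyl-1,3,2-dioxastannolane on O1/O2; not isolated) | CC(C)(C)[Si](C)(C)O[C@@H]1C=C[C@@H](O[Si](C)(C)C(C)(C)C)[C@H]2O[Sn](CCCC)(CCCC)O[C@H]12 | intermediate
9 | (2R,3R,6R)-2-hydroxy-3,6-bis(tert-butyldimethylsilyloxy)cyclohex-4-en-1-one (O2/O3 cis, O6 on the other face) | CC(C)(C)[Si](C)(C)O[C@@H]1C=C[C@@H](O[Si](C)(C)C(C)(C)C)C(=O)[C@@H]1O | intermediate
10 | (2S,3R,6R)-3,6-bis(tert-butyldimethylsilyloxy)-1-methylidenecyclohex-4-en-2-ol (key-step precursor) | C=C1[C@H](O)[C@H](O[Si](C)(C)C(C)(C)C)C=C[C@H]1O[Si](C)(C)C(C)(C)C | intermediate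
11 | cyclic O1,O7-osmate ester of 12 (hexavalent osmium glycolate) chelated by TMEDA (not isolated; ligand drawn as a separate component) | O=[Os]1(=O)OC[C@@]2(O1)[C@H](O)[C@H](O[Si](C)(C)C(C)(C)C)C=C[C@H]2O[Si](C)(C)C(C)(C)C.CN(C)CCN(C)C | intermediate
12 | (1R,2R,3R,6R)-3,6-bis(tert-butyldimethylsilyloxy)-1-(hydroxymethyl)cyclohex-4-ene-1,2-diol (O1, O2, O3 on one face; C7 and O6 on the other) | OC[C@@]1(O)[C@H](O)[C@H](O[Si](C)(C)C(C)(C)C)C=C[C@H]1O[Si](C)(C)C(C)(C)C | intermediate
13 | [(1R,2R,3R,6R)-2-benzoyloxy-3,6-bis(tert-butyldimethylsilyloxy)-1-hydroxycyclohex-4-en-1-yl]methyl benzoate | O=C(OC[C@@]1(O)[C@H](OC(=O)c2ccccc2)[C@H](O[Si](C)(C)C(C)(C)C)C=C[C@H]1O[Si](C)(C)C(C)(C)C)c1ccccc1 | intermediate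
14 | [(1S,2R,3R,6R)-2-benzoyloxy-1,3,6-trihydroxycyclohex-4-en-1-yl]methyl benzoate | O=C(OC[C@@]1(O)[C@H](OC(=O)c2ccccc2)[C@H](O)C=C[C@H]1O)c1ccccc1 | intermediate
15 | [(1S,2R,3R,6S)-2-benzoyloxy-3-hydroxy-7-oxabicyclo[4.1.0]hept-4-en-1-yl]methyl benzoate | O=C(OC[C@]12O[C@H]1C=C[C@@H](O)[C@H]2OC(=O)c1ccccc1)c1ccccc1 | target

**Step count and risk**

Total step count: 12. Longest linear sequence: 12 steps (from 1).

Steps most likely to fail:

Step 8 (methylenation of ketol 9). The β,γ-unsaturated α-hydroxy-α′-silyloxy ketone may enolise toward C6 or C2 under the Lewis-acidic reagent, with loss of a silyloxy group and aromatisation or acyloin-type epimerisation at C2, and the free hydroxyl may consume reagent. The fallback sets out from diol 7 and comes back to the route at 10; it also bypasses the mono-oxidation of step 7. Diol 7 is mono-silylated with TESCl and imidazole in DMF at 0 °C (the two hydroxyls are homotopic, so only over-silylation has to be controlled) to give the 2-O-triethylsilyl ether F1. Dess–Martin periodinane with NaHCO3 in CH2Cl2 then oxidises the remaining hydroxyl to the fully protected ketone F2. Petasis methylenation with Cp2TiMe2 in toluene at 65 °C gives the methylidene silyl ether F3. PPTS in MeOH at 0 °C should remove the more labile triethylsilyl ether selectively and deliver 10.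

Step 12 (oxirane closure). Phosphorus may also activate the allylic C3 hydroxyl, leading to allylic substitution by the hydrazide or elimination; the basic betaine may shift the benzoyl group from O2 to the cis O3; and activation next to the quaternary centre may be slow. The fallback sets out from 14 and comes back at 15. Catalytic Bu2SnO with TsCl and Et3N in CH2Cl2 at 0 °C should bind only the vicinal C1/C6 diol and sulfonylate its secondary oxygen, leaving the isolated C3 hydroxyl, to give the 6-O-tosylate F6. DBU in CH2Cl2 then lets O1 displace the tosylate with inversion at C6, which gives 15.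

Step 9 (directed dihydroxylation). The ring alkene may be osmylated under homoallylic direction, facial control may erode if the C2 hydroxyl lies in the plane of the methylene, or the osmate chelate may resist cleavage without silyl loss. The fallback sets out from 10 and comes back at 13. Hydroxyl-directed epoxidation with catalytic VO(acac)2 and t-BuOOH in CH2Cl2 at 0 °C should place the oxygen on the O2 face of C1=C7 and give the spiro-epoxy alcohol F4. Benzoic acid with Ti(OiPr)4 in CH2Cl2 opens this oxirane at the unhindered C7 and gives the 7-O-benzoyl diol F5. Benzoylation of O2 with BzCl, pyridine and DMAP then gives 13.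

Further compounds
F1 | step 8 | (1R,2S,3R,6R)-3,6-bis(tert-butyldimethylsilyloxy)-2-(triethylsilyloxy)cyclohex-4-en-1-ol | CC(C)(C)[Si](C)(C)O[C@@H]1C=C[C@@H](O[Si](C)(C)C(C)(C)C)[C@@H](O)[C@@H]1O[Si](CC)(CC)CC
F2 | step 8 | 3,6-bis(tert-butyldimethylsilyloxy)-2-(triethylsilyloxy)cyclohex-4-en-1-one (configuration as in 9) | CC(C)(C)[Si](C)(C)O[C@@H]1C=C[C@@H](O[Si](C)(C)C(C)(C)C)C(=O)[C@@H]1O[Si](CC)(CC)CC
F3 | step 8 | 2-O-triethylsilyl ether of 10 | CC(C)(C)[Si](C)(C)O[C@@H]1C=C[C@@H](O[Si](C)(C)C(C)(C)C)C(=C)[C@@H]1O[Si](CC)(CC)CC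
F4 | step 9 | spiro-epoxy alcohol: C1,C7-oxirane of 10 with the oxirane oxygen cis to the C2 hydroxyl | O1C[C@]12[C@H](O)[C@H](O[Si](C)(C)C(C)(C)C)C=C[C@H]2O[Si](C)(C)C(C)(C)C
F5 | step 9 | 7-O-benzoate of 12 | O=C(OC[C@@]1(O)[C@H](O)[C@H](O[Si](C)(C)C(C)(C)C)C=C[C@H]1O[Si](C)(C)C(C)(C)C)c1ccccc1
F6 | step 12 | 6-O-(p-tolylsulfonyl) derivative of 14 | O=C(OC[C@@]1(O)[C@H](OC(=O)c2ccccc2)[C@H](O)C=C[C@H]1OS(=O)(=O)c1ccc(C)cc1)c1ccccc1
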